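**Plan**

- Numbering used here: carbocycle C1 (CH bearing the side chain), C2 (CHMe), C3 (C(Me)OH), C4 (CHOAc), C5 (C(Me)OH), C6 (CHOH); chain C7–C12 counted from the pyranone.
- Cuts: C10–C11 (Stille); the four ring C–O bonds (C4–O/C5–O by osmylation, C3–O/C6–O by singlet oxygen) back to a cyclohexa-1,3-diene; ring bond C1–C2 (6π electrocyclization) back to an open-chain triene; C5–C6 of that triene (Suzuki–Miyaura).
- Enabling feature: the four oxygens on C3–C6 are contiguous and all on one face, and the carbon groups on C1 and C2 are cis on the other face. The ring is therefore a masked cis-5,6-disubstituted cyclohexa-1,3-diene (C3=C4–C5=C6), the disrotatory product of an (E,Z,E)-triene.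
- Forward order: the γ-pyranone ring is made first (steps 1–3) and turned into a dienylstannane (4–6); the cyclohexane ring is closed afterwards from an acyclic trienyne (step 9) and oxygenated (11–15); the halves are joined last (16).
- Stereochemistry: C1/C2 cis from orbital symmetry; C3–O/C6–O from 1O2 anti to the C1/C2 groups; C4–O/C5–O from osmylation on the peroxide face; absolute configuration from a cinchona-amine-catalysed kinetic resolution of the racemic endoperoxide (step 12). The peroxide bridge masks O3/O6, so only O4 is acetylated.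

Key step: step 9

Remark: compounds 18–21 are racemates (names carry "rac"); their SMILES show the enantiomer that step 12 retains.

**Step 1**
Reactants: 1 methyl 2-methyl-3-oxopentanoate; 2 N-methoxy-N-methylpropanamide
Product: 3 methyl 2,4-dimethyl-3,5-dioxoheptanoate
Conditions: LiN(iPr)2 (2.2 equiv), THF, −78 to 0 °C; then 2, −78 °C to rt; aq. HCl work-up
Reagents that add atoms: none
Why: Acylation of the β-keto ester dianion at its more nucleophilic γ-carbon by the Weinreb amide, whose chelated tetrahedral adduct survives until work-up and so stops at the ketone; the two enolizable methine centers are lost in step 2.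

**Step 2**
Reactants: 3 methyl 2,4-dimethyl-3,5-dioxoheptanoate
Product: 4 6-ethyl-4-hydroxy-3,5-dimethyl-2H-pyran-2-one
Conditions: DBU (1.5 equiv), toluene, 80 °C; aq. HCl work-up
Reagents that add atoms: none
Why: Base-mediated enol-lactonization (6-exo-trig acyl substitution of the methyl ester by the C5 enolate oxygen) should drain the tricarbonyl equilibrium into the stable 4-hydroxy-2-pyranone.

**Step 3**
Reactants: 4 6-ethyl-4-hydroxy-3,5-dimethyl-2H-pyran-2-one
Product: 5 2-ethyl-6-methoxy-3,5-dimethyl-4H-pyran-4-one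
Conditions: MeOTf (1.2 equiv), CH2Cl2, 0 °C to rt; then aq. NaHCO3
Reagents that add atoms: methyl trifluoromethanesulfonate, COS(=O)(=O)C(F)(F)F
Why: O-methylation with a hard methylating agent should occur at the more basic lactone carbonyl oxygen, and loss of the 4-OH proton then gives the 2-methoxy-4-pyranone regioisomer rather than the 4-methoxy-2-pyranone.

**Step 4**
Reactants: 6 (E)-3-(tributylstannyl)prop-2-en-1-ol
Product: 7 (E)-3-(tributylstannyl)prop-2-enal
Conditions: MnO2 (10 equiv), CH2Cl2, rt
Reagents that add atoms: none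
Why: MnO2 oxidizes the allylic alcohol selectively to the enal under neutral conditions that leave the C–Sn bond and the E geometry untouched.

**Step 5**
Reactants: 5 2-ethyl-6-methoxy-3,5-dimethyl-4H-pyran-4-one; 7 (E)-3-(tributylstannyl)prop-2-enal
Product: 8 2-[(4E)-3-hydroxy-5-(tributylstannyl)pent-4-en-2-yl]-6-methoxy-3,5-dimethyl-4H-pyran-4-one
Conditions: LiN(SiMe3)2 (1.05 equiv), THF, −78 °C; then 7, −78 °C; AcOH quench
Reagents that add atoms: none
Why: LiN(SiMe3)2 removes a proton from the CH2 of the 2-ethyl group, which is vinylogously activated by the C4 carbonyl, and the extended enolate adds 1,2 to the enal (aldol addition); the two new stereocenters are left uncontrolled because both disappear in step 6.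

**Step 6**
Reactants: 8 2-[(4E)-3-hydroxy-5-(tributylstannyl)pent-4-en-2-yl]-6-methoxy-3,5-dimethyl-4H-pyran-4-one
Product: 10 2-methoxy-3,5-dimethyl-6-[(2E,4E)-5-(tributylstannyl)penta-2,4-dien-2-yl]-4H-pyran-4-one, via mesylate 9 (not isolated)
Conditions: MsCl, Et3N, CH2Cl2, 0 °C; then DBU, rt
Reagents that add atoms: none
Why: Mesylation of the secondary carbinol followed by DBU-induced E1cB elimination through the acidic pyranyl-CH(Me) position should give the conjugated (E,E)-diene, the E geometry of the new trisubstituted alkene being the thermodynamic one and the vinylstannane being inert.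

**Step 7**
Reactants: 11 2-[(E)-2-bromoethenyl]-6-methyl-1,3,6,2-dioxazaborocane-4,8-dione (MIDA boronate); 12 propyne
Product: 13 6-methyl-2-[(1E)-pent-1-en-3-yn-1-yl]-1,3,6,2-dioxazaborocane-4,8-dione
Conditions: PdCl2(PPh3)2 (3 mol %), CuI (6 mol %), Et3N, THF, rt
Reagents that add atoms: none
Why: Sonogashira coupling at the C–Br bond proceeds with retention of the E geometry, and the sp3-hybridized boron of the MIDA boronate does not transmetalate under anhydrous conditions.

**Step 8**
Reactants: 14 (E)-2-methylbut-2-enal (tiglic aldehyde)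
Product: 15 (2Z,4E)-2-iodo-4-methylhexa-2,4-diene
Conditions: EtPPh3I, n-BuLi, THF, rt; I2, −78 °C; NaN(SiMe3)2, −20 °C; then 14, −78 °C to rt
Reagents that add atoms: ethyltriphenylphosphonium iodide, CC[P+](c1ccccc1)(c1ccccc1)c1ccccc1.[I-]; iodine, II
Why: Stork–Zhao iodo-olefination, in which the non-stabilized α-iodo ylide made in the flask adds under kinetic control to give the Z-iodoalkene (iodine cis to the dienyl chain), sets the geometry of the future central triene alkene while the E-alkene of 14 is untouched.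

**Step 9**
Reactants: 15 (2Z,4E)-2-iodo-4-methylhexa-2,4-diene; 13 6-methyl-2-[(1E)-pent-1-en-3-yn-1-yl]-1,3,6,2-dioxazaborocane-4,8-dione
Product: 18 rac-(5S,6S)-1,3,6-trimethyl-5-(prop-1-yn-1-yl)cyclohexa-1,3-diene, via boronic acid 16 (not isolated), via triene 17 (not isolated)
Conditions: Pd(OAc)2 (5 mol %), SPhos (2-dicyclohexylphosphino-2′,6′-dimethoxybiphenyl, 10 mol %), K3PO4 (3 equiv), dioxane/H2O 5:1, 60 °C; then 110 °C, sealed tube
Reagents that add atoms: none
Why: Hydrolysis of the MIDA boronate releases boronic acid 16 slowly, and Suzuki–Miyaura coupling (oxidative addition of zerovalent palladium into the C–I bond of 15, transmetalation, reductive elimination, each with retention of alkene geometry) gives the (2E,4Z,6E)-triene 17, which on heating undergoes a thermal six-electron electrocyclization. The closest known reaction type is the cross-coupling/6π-electrocyclization cascade of (E,Z,E)-hexatrienes to cyclohexa-1,3-dienes. The six-membered ring is closed in the disrotatory 6π mode, the new σ bond joining the two triene termini C2 and C7 of 17. Both new stereocenters (C5 and C6 of 18) arise in this one event and their cis relation is fixed by orbital symmetry together with the E geometry of both terminal alkenes; no element controls the absolute sense, so 18 is racemic and the single enantiomer is secured in step 12. The step needs retention of the Z geometry at the central alkene and exclusive six-electron closure, and the substrate secures both: the Z-iodide couples with retention, the E-configured termini carry no cis allylic hydrogen for a competing [1,7]-hydrogen shift, and the alkyne cannot join a thermal closure at this temperature.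

**Step 10**
Reactants: 18 rac-(5S,6S)-1,3,6-trimethyl-5-(prop-1-yn-1-yl)cyclohexa-1,3-diene
Product: 20 rac-(5S,6S)-5-[(E)-2-iodoprop-1-en-1-yl]-1,3,6-trimethylcyclohexa-1,3-diene, via alkenylzirconocene 19 (not isolated)
Conditions: Cp2Zr(H)Cl (2.5 equiv), THF, rt to 45 °C; then I2, −20 °C
Reagents that add atoms: iodine, II
Why: Hydrozirconation (syn addition of Zr–H) of the 2-alkyne should place zirconium, after equilibration with excess reagent, on the less hindered methyl-bearing carbon, and iodinolysis with retention gives the E-2-iodoalkene, the trisubstituted ring alkenes being much slower to hydrozirconate.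

**Step 11**
Reactants: 20 rac-(5S,6S)-5-[(E)-2-iodoprop-1-en-1-yl]-1,3,6-trimethylcyclohexa-1,3-diene
Product: 21 rac-(1R,4S,7S,8S)-8-[(E)-2-iodoprop-1-en-1-yl]-1,5,7-trimethyl-2,3-dioxabicyclo[2.2.2]oct-5-ene
Conditions: O2, 5,10,15,20-tetraphenylporphyrin (1 mol %), CH2Cl2, white LED, −20 °C
Reagents that add atoms: dioxygen, O=O
Why: Singlet-oxygen [4+2] cycloaddition to the cisoid diene from the face opposite the two cis substituents at C5 and C6 should set both bridgehead C–O stereocenters (future C3–O and C6–O) anti to those substituents, the iodoalkene being too electron-poor for the ene reaction.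

**Step 12**
Reactants: 21 rac-(1R,4S,7S,8S)-8-[(E)-2-iodoprop-1-en-1-yl]-1,5,7-trimethyl-2,3-dioxabicyclo[2.2.2]oct-5-ene
Product: 22 (1R,4S,7S,8S)-8-[(E)-2-iodoprop-1-en-1-yl]-1,5,7-trimethyl-2,3-dioxabicyclo[2.2.2]oct-5-ene
Conditions: 9-O-acetylcupreidine (10 mol %), CH2Cl2, rt, stopped at about 55–60% conversion; chromatography
Reagents that add atoms: none
Why: Chiral-amine-catalysed Kornblum–DeLaMare rearrangement run as a kinetic resolution, in which the catalyst removes the only peroxide α-hydrogen (C4–H) faster from one enantiomer and converts it to the 4-hydroxy enone, so that unreacted 22 should be recovered enantioenriched past half conversion and the absolute configuration of the four existing stereocenters is fixed (the pseudoenantiomeric 9-O-acetylcupreine is taken if the sense of discrimination proves opposite).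

**Step 13**
Reactants: 22 (1R,4S,7S,8S)-8-[(E)-2-iodoprop-1-en-1-yl]-1,5,7-trimethyl-2,3-dioxabicyclo[2.2.2]oct-5-ene
Product: 23 (1R,4S,5R,6S,7S,8S)-8-[(E)-2-iodoprop-1-en-1-yl]-1,5,7-trimethyl-2,3-dioxabicyclo[2.2.2]octane-5,6-diol
Conditions: OsO4 (5 mol %), NMO (1.5 equiv), acetone/H2O 4:1, 0 °C to rt
Reagents that add atoms: osmium tetroxide, O=[Os](=O)(=O)=O; N-methylmorpholine N-oxide, C[N+]1([O-])CCOCC1; water, O
Why: Upjohn dihydroxylation (concerted syn addition of OsO4) of the trisubstituted ring alkene should occur on the face syn to the peroxide bridge, because the other face is covered by the C7 methyl and the C8 alkenyl group, and so sets the last two stereocenters while the less reactive iodoalkene is spared.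

**Step 14**
Reactants: 23 (1R,4S,5R,6S,7S,8S)-8-[(E)-2-iodoprop-1-en-1-yl]-1,5,7-trimethyl-2,3-dioxabicyclo[2.2.2]octane-5,6-diol
Product: 24 (1R,4S,5R,6S,7S,8S)-5-hydroxy-8-[(E)-2-iodoprop-1-en-1-yl]-1,5,7-trimethyl-2,3-dioxabicyclo[2.2.2]octan-6-yl acetate
Conditions: Ac2O (3 equiv), pyridine, 0 °C to rt
Reagents that add atoms: acetic anhydride, CC(=O)OC(C)=O
Why: Acetylation should take place only at the single secondary hydroxyl, since the tertiary one is unreactive under these conditions and the peroxide bridge keeps the other two oxygens masked, and pyridine is too weak a base to trigger the peroxide rearrangement used in step 12.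

**Step 15**
Reactants: 24 (1R,4S,5R,6S,7S,8S)-5-hydroxy-8-[(E)-2-iodoprop-1-en-1-yl]-1,5,7-trimethyl-2,3-dioxabicyclo[2.2.2]octan-6-yl acetate
Product: 25 (1R,2S,3S,4S,5S,6R)-2,3,6-trihydroxy-4-[(E)-2-iodoprop-1-en-1-yl]-2,5,6-trimethylcyclohexyl acetate
Conditions: thiourea (1.5 equiv), MeOH (wet), rt
Reagents that add atoms: none
Why: Thiourea reduces the O–O bond without breaking a C–O bond, so both carbinol configurations are retained and the acetate, the tertiary alcohols and the iodoalkene should survive.

**Step 16**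
Reactants: 25 (1R,2S,3S,4S,5S,6R)-2,3,6-trihydroxy-4-[(E)-2-iodoprop-1-en-1-yl]-2,5,6-trimethylcyclohexyl acetate; 10 2-methoxy-3,5-dimethyl-6-[(2E,4E)-5-(tributylstannyl)penta-2,4-dien-2-yl]-4H-pyran-4-one
Product: 26 Amaurone A
Conditions: Pd2(dba)3 (5 mol %), AsPh3 (20 mol %), CuI (10 mol %), DMF, rt, in the dark
Reagents that add atoms: none
Why: Stille coupling of the E-iodoalkene with the (E,E)-dienylstannane proceeds with retention at both sp2 carbons under neutral conditions that tolerate the free hydroxyls and the acetate, and so completes the all-E triene.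

**Compound list**

1 | methyl 2-methyl-3-oxopentanoate | CCC(=O)C(C)C(=O)OC | starting material
2 | N-methoxy-N-methylpropanamide | CCC(=O)N(C)OC | starting material
3 | methyl 2,4-dimethyl-3,5-dioxoheptanoate (diastereomers and enol forms) | CCC(=O)C(C)C(=O)C(C)C(=O)OC | intermediate
4 | 6-ethyl-4-hydroxy-3,5-dimethyl-2H-pyran-2-one | CCc1oc(=O)c(C)c(O)c1C | intermediate
5 | 2-ethyl-6-methoxy-3,5-dimethyl-4H-pyran-4-one | CCc1oc(OC)c(C)c(=O)c1C | intermediate
6 | (E)-3-(tributylstannyl)prop-2-en-1-ol | CCCC[Sn](CCCC)(CCCC)/C=C/CO | starting material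
7 | (E)-3-(tributylstannyl)prop-2-enal | CCCC[Sn](CCCC)(CCCC)/C=C/C=O | intermediate
8 | 2-[(4E)-3-hydroxy-5-(tributylstannyl)pent-4-en-2-yl]-6-methoxy-3,5-dimethyl-4H-pyran-4-one (diastereomer mixture) | COc1oc(C(C)C(O)/C=C/[Sn](CCCC)(CCCC)CCCC)c(C)c(=O)c1C | intermediate
9 | (1E)-4-(6-methoxy-3,5-dimethyl-4-oxo-4H-pyran-2-yl)-1-(tributylstannyl)pent-1-en-3-yl methanesulfonate | COc1oc(C(C)C(OS(C)(=O)=O)/C=C/[Sn](CCCC)(CCCC)CCCC)c(C)c(=O)c1C | intermediate
10 | 2-methoxy-3,5-dimethyl-6-[(2E,4E)-5-(tributylstannyl)penta-2,4-dien-2-yl]-4H-pyran-4-one | COc1oc(/C(C)=C/C=C/[Sn](CCCC)(CCCC)CCCC)c(C)c(=O)c1C | intermediate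
11 | 2-[(E)-2-bromoethenyl]-6-methyl-1,3,6,2-dioxazaborocane-4,8-dione | CN1CC(=O)OB(/C=C/Br)OC(=O)C1 | starting material
12 | propyne | CC#C | starting material
13 | 6-methyl-2-[(1E)-pent-1-en-3-yn-1-yl]-1,3,6,2-dioxazaborocane-4,8-dione | CC#C/C=C/B1OC(=O)CN(C)CC(=O)O1 | intermediate
14 | (E)-2-methylbut-2-enal | C/C=C(\C)C=O | starting material
15 | (2Z,4E)-2-iodo-4-methylhexa-2,4-diene | C/C(I)=C/C(C)=C/C | intermediate
16 | [(1E)-pent-1-en-3-yn-1-yl]boronic acid | CC#C/C=C/B(O)O | intermediate
17 | (2E,4Z,6E)-3,5-dimethyldeca-2,4,6-trien-8-yne | CC#C/C=C/C(C)=C\C(C)=C\C | intermediate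
18 | rac-(5S,6S)-1,3,6-trimethyl-5-(prop-1-yn-1-yl)cyclohexa-1,3-diene (cis) | CC#C[C@@H]1[C@H](C)C(C)=CC(C)=C1 | intermediate
19 | chlorobis(cyclopentadienyl){(1E)-1-[rac-(1S,6S)-3,5,6-trimethylcyclohexa-2,4-dien-1-yl]prop-1-en-2-yl}zirconium (cyclopentadienyl rings drawn σ-bonded) | Cl[Zr](C1C=CC=C1)(C1C=CC=C1)/C(C)=C/[C@@H]1[C@H](C)C(C)=CC(C)=C1 | intermediate
20 | rac-(5S,6S)-5-[(E)-2-iodoprop-1-en-1-yl]-1,3,6-trimethylcyclohexa-1,3-diene | I/C(C)=C/[C@@H]1[C@H](C)C(C)=CC(C)=C1 | intermediate
21 | rac-(1R,4S,7S,8S)-8-[(E)-2-iodoprop-1-en-1-yl]-1,5,7-trimethyl-2,3-dioxabicyclo[2.2.2]oct-5-ene | I/C(C)=C/[C@@H]1[C@H](C)[C@@]2(C)OO[C@@H]1C(C)=C2 | intermediate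
22 | (1R,4S,7S,8S)-8-[(E)-2-iodoprop-1-en-1-yl]-1,5,7-trimethyl-2,3-dioxabicyclo[2.2.2]oct-5-ene (single enantiomer) | I/C(C)=C/[C@@H]1[C@H](C)[C@@]2(C)OO[C@@H]1C(C)=C2 | intermediate
23 | (1R,4S,5R,6S,7S,8S)-8-[(E)-2-iodoprop-1-en-1-yl]-1,5,7-trimethyl-2,3-dioxabicyclo[2.2.2]octane-5,6-diol | I/C(C)=C/[C@@H]1[C@H](C)[C@@]2(C)OO[C@@H]1[C@](C)(O)[C@@H]2O | intermediate
24 | (1R,4S,5R,6S,7S,8S)-5-hydroxy-8-[(E)-2-iodoprop-1-en-1-yl]-1,5,7-trimethyl-2,3-dioxabicyclo[2.2.2]octan-6-yl acetate | I/C(C)=C/[C@@H]1[C@H](C)[C@@]2(C)OO[C@@H]1[C@](C)(O)[C@@H]2OC(C)=O | intermediate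
25 | (1R,2S,3S,4S,5S,6R)-2,3,6-trihydroxy-4-[(E)-2-iodoprop-1-en-1-yl]-2,5,6-trimethylcyclohexyl acetate | I/C(C)=C/[C@@H]1[C@H](C)[C@@](C)(O)[C@@H](OC(C)=O)[C@@](C)(O)[C@H]1O | intermediate
26 | Amaurone A; (1R,2S,3S,4R,5S,6R)-2,3,6-trihydroxy-4-[(1E,3E,5E)-6-(6-methoxy-3,5-dimethyl-4-oxo-4H-pyran-2-yl)-2-methylhepta-1,3,5-trien-1-yl]-2,5,6-trimethylcyclohexyl acetate | COc1oc(/C(C)=C/C=C/C(C)=C/[C@@H]2[C@H](C)[C@@](C)(O)[C@@H](OC(C)=O)[C@@](C)(O)[C@H]2O)c(C)c(=O)c1C | target

**Step count and risks**

Total steps: 16. Longest linear sequence: 9 steps (14 to 26, steps 8–16).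

Steps most likely to fail:

1. Step 12. The catalyst may discriminate the two enantiomers too weakly in the base-induced peroxide rearrangement, or the wanted enantiomer may be eroded at the conversion needed. Fallback (sets out from 21, returns at 22): physical instead of kinetic resolution. Racemic 21 is separated by preparative chromatography on a polysaccharide-based chiral stationary phase, the (1R,4S,7S,8S) enantiomer is carried on as 22 and the antipode is discarded; no new compound (F0).

2. Step 13. Facial selectivity may be poor (osmylation anti to the peroxide bridge, driven by lone-pair repulsion), or the iodoalkene may be over-oxidized.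

3. Step 8. The iodo-olefination of an enal may show poor Z-selectivity and loss of iodine. Fallback (sets out from 14, returns at 18 through 17): Still–Gennari olefination of 14 with methyl 2-[bis(2,2,2-trifluoroethoxy)phosphoryl]propanoate (KN(SiMe3)2, 18-crown-6, THF, −78 °C) should give methyl (2Z,4E)-2,4-dimethylhexa-2,4-dienoate F1. Reduction with i-Bu2AlH gives (2Z,4E)-2,4-dimethylhexa-2,4-dien-1-ol F2, and MnO2 oxidation gives (2Z,4E)-2,4-dimethylhexa-2,4-dienal F3. Horner–Wadsworth–Emmons reaction of F3 with diethyl but-2-yn-1-ylphosphonate (LiN(SiMe3)2, THF) builds the E-enyne and gives triene 17 directly, which is heated (toluene, 110 °C) to 18.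

**Further compounds**

F0 | step 12 | none | none
F1 | step 8 | methyl (2Z,4E)-2,4-dimethylhexa-2,4-dienoate | C/C=C(C)/C=C(C)\C(=O)OC
F2 | step 8 | (2Z,4E)-2,4-dimethylhexa-2,4-dien-1-ol | C/C=C(C)/C=C(C)\CO
F3 | step 8 | (2Z,4E)-2,4-dimethylhexa-2,4-dienal | C/C=C(C)/C=C(C)\C=O
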